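**Direct plan and its weak steps**

A direct plan would make ring C first and ring A last: aldehyde A1 and bis(silyloxy)diene A2 would be joined by a Ti(OiPr)4/(S)-BINOL-catalysed hetero-Diels–Alder reaction to dihydropyranone ester A3, which would set C2.
A3 would be turned in three operations (Me3SnOH; i-BuOCOCl; CH2N2) into diazoketone A4.
Light would then trigger a Wolff rearrangement of A4, and the vinylketene would combine with geranyl siloxyalkyne A5 in a Danheiser benzannulation to chromanone A6; desilylation and acidic loss of the acetals would finish.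
Weak step 1, the cycloaddition that sets C2: the diene is deactivated by its ester and untested with this catalyst, so the face selectivity would be a guess, and the β-alkoxy ketone stereocentre (open to E1cB ring opening) would then have to survive seven more steps.
Weak step 2, the run from ester A3 to diazoketone A4, together with the peroxide oxygenation that leads to A5: tin, diazomethane and peroxide chemistry that adds one carbon and closes no ring.
Weak step 3, the benzannulation: four pericyclic events in a row on an enone-bearing dihydropyranone, a substrate class never tried, placed late, where it would consume both advanced fragments at 80 °C next to the geranyl alkenes.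

**Retrosynthetic overview of the new route**

Key cut, C2–C1′: C2 is the only stereocentre, lies β to the C4 carbonyl and carries ring B, so ring B would come last, as boronic acid 16, onto the flat, achiral chromone 12 by rhodium-catalysed asymmetric 1,4-addition, which would form the last C–C bond of the skeleton and C2 in one catalytic step.
Ring A would be bought as phloroglucinol; in the target its local mirror plane runs through C6 (geranyl) and C8a–O1, so silylating one oxygen (future O1) lets directed lithiation put the geranyl group on the carbon between the two OMOM groups (C6), after which the two remaining CH positions are equivalent and 6- versus 8-geranyl isomers cannot arise.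
Ring order: A (bought), then C by O1–C2 closure of the freed O1 phenoxide onto an ynone (6-endo), then ring B joined; every compound before step 8 is achiral.
Answers to the weak steps: C2 is set in the last step but one, under ligand control, and then meets only one acidic step; no step only changes an activating group; the risk sits in one catalytic step fed by a five-step arm and a two-step arm.

Key step: step 8

Remarks: geranyl = (2E)-3,7-dimethylocta-2,6-dien-1-yl; MOM = methoxymethyl.
Assumption: Weinreb amide 8 is taken as a purchasable reagent (it is otherwise one step from 3-(trimethylsilyl)propiolic acid).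
Assumption: the sense of induction in step 8 is assigned by analogy with cyclic enones; should a first run show the opposite sense, the (1R,4R) ligand would be used.

**Route**

Step 1
Reactants: 1 phloroglucinol
Product: 2 5-(triisopropylsilyloxy)benzene-1,3-diol
Conditions: i-Pr3SiCl (1.0 equiv), 1 (3 equiv), imidazole, DMF, 0 °C → rt
Reagents that add atoms: triisopropylsilyl chloride, CC(C)[Si](Cl)(C(C)C)C(C)C
Why: Silylation of one phenol of the threefold-symmetric triol (silyl ether formation), run with the silyl chloride as the limiting reagent so that the monoether dominates, marks the oxygen that becomes O1; the excess of water-soluble 1 is washed out.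

Step 2
Reactants: 2 5-(triisopropylsilyloxy)benzene-1,3-diol
Product: 3 [3,5-bis(methoxymethoxy)phenoxy]triisopropylsilane
Conditions: MeOCH2Cl (2.5 equiv), i-Pr2NEt, CH2Cl2, 0 °C → rt
Reagents that add atoms: chloromethyl methyl ether, COCCl
Why: Base-mediated O-alkylation of both remaining phenols (methoxymethyl ether formation) installs groups that direct lithiation, resist organolithium reagents and fluoride, and leave 3 with a mirror plane through the silyloxy carbon.

Step 3
Reactants: 3 [3,5-bis(methoxymethoxy)phenoxy]triisopropylsilane; 4 geranyl bromide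
Product: 6 [4-geranyl-3,5-bis(methoxymethoxy)phenoxy]triisopropylsilane, via aryllithium 5 (not isolated)
Conditions: n-BuLi (1.15 equiv), THF, 0 °C, 1 h; then 4, −78 °C → rt
Reagents that add atoms: none
Why: Directed ortho-metalation removes the only proton flanked by two OMOM groups, para to the silyloxy group, and SN2 alkylation of aryllithium 5 at the primary allylic carbon of 4 keeps the E alkene, so the geranyl group lands on the future C6 with no isomer possible.

Step 4
Reactants: 6 [4-geranyl-3,5-bis(methoxymethoxy)phenoxy]triisopropylsilane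
Product: 7 [2-bromo-4-geranyl-3,5-bis(methoxymethoxy)phenoxy]triisopropylsilane
Conditions: NBS (1.0 equiv), CH2Cl2, −78 → −20 °C, dark
Reagents that add atoms: N-bromosuccinimide, O=C1CCC(=O)N1Br
Why: Electrophilic aromatic bromination of the trioxygenated ring is far faster at low temperature than attack of NBS on the trisubstituted alkenes, and the two open ring positions are equivalent, so one equivalent of NBS should give a single monobromide that marks the future C4a.

Step 5
Reactants: 7 [2-bromo-4-geranyl-3,5-bis(methoxymethoxy)phenoxy]triisopropylsilane; 8 N-methoxy-N-methyl-3-(trimethylsilyl)prop-2-ynamide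
Product: 12 6-geranyl-5,7-bis(methoxymethoxy)-4H-chromen-4-one, via aryllithium 9 (not isolated), via silyl ynone 10 (not isolated), via hydroxy ynone 11 (not isolated)
Conditions: t-BuLi (2.05 equiv), Et2O, −78 °C; 8, −78 → −30 °C; aq. NH4Cl; then Bu4NF (2.2 equiv), THF–MeOH (10:1), 0 °C → rt
Reagents that add atoms: none
Why: Bromine–lithium exchange at −78 °C outruns deprotonation of the benzylic allylic CH2, aryllithium 9 is acylated once by Weinreb amide 8 through its stable chelate (Weinreb ketone synthesis), and fluoride then strips both silyl groups so that the freed O1 phenoxide adds 6-endo to the terminal ynone of 11 (oxa-Michael addition), which closes ring C; only the formerly silylated oxygen is free, which fixes geranyl at C6 and not C8.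

Step 6
Reactants: 13 3-methoxycatechol
Product: 14 1-methoxy-2,3-bis(methoxymethoxy)benzene
Conditions: MeOCH2Cl (2.5 equiv), i-Pr2NEt, CH2Cl2, 0 °C → rt
Reagents that add atoms: chloromethyl methyl ether, COCCl
Why: Base-mediated double O-alkylation of the catechol (methoxymethyl ether formation) gives a 1,2,3-trisubstituted arene whose acetals tolerate borylation and aqueous base.

Step 7
Reactants: 14 1-methoxy-2,3-bis(methoxymethoxy)benzene
Product: 16 [3-methoxy-4,5-bis(methoxymethoxy)phenyl]boronic acid, via pinacol boronate 15 (not isolated)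
Conditions: [Ir(OMe)(cod)]2 (1.5 mol%), 4,4′-di-tert-butyl-2,2′-bipyridine (3 mol%), B2pin2 (0.55 equiv), THF, 80 °C; then NaIO4, NH4OAc, acetone–H2O, rt
Reagents that add atoms: bis(pinacolato)diboron, CC1(C)OB(OC1(C)C)B1OC(C)(C)C(C)(C)O1; water, O
Why: Iridium-catalysed C–H borylation is steered by sterics to the only CH without an ortho substituent, C5 of 14, which is the carbon that must bond to C2, and periodate cleavage of the pinacol ester at neutral pH frees the boronic acid without touching the acetals.

Step 8
Reactants: 12 6-geranyl-5,7-bis(methoxymethoxy)-4H-chromen-4-one; 16 [3-methoxy-4,5-bis(methoxymethoxy)phenyl]boronic acid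
Product: 17 (2S)-6-geranyl-5,7-bis(methoxymethoxy)-2-[3-methoxy-4,5-bis(methoxymethoxy)phenyl]-2,3-dihydro-4H-chromen-4-one
Conditions: [RhCl(C2H4)2]2 (2.5 mol%), (1S,4S)-2,5-diphenylbicyclo[2.2.2]octa-2,5-diene (5.5 mol%), KOH (0.2 equiv), 16 (2.5 equiv), 1,4-dioxane–H2O (10:1), 30 °C, argon
Reagents that add atoms: none
Why: Hydroxide turns the chloride precatalyst into a rhodium hydroxide that carries the chiral diene, transmetalation with 16 gives an aryl–rhodium species that inserts the C2=C3 bond of 12, and water protonates the resulting oxa-π-allyl rhodium enolate to release 17 and the rhodium hydroxide. The closest known reaction type is the rhodium-catalysed asymmetric 1,4-addition of arylboronic acids to chromones (Hayashi–Miyaura reaction), which gives flavanones directly. No ring is closed; the step forms the C2–C1′ bond and the only stereocentre, and C2 is controlled by the ligand alone: the (S,S) diene is the hand expected, from the model for cyclic enones, to deliver the aryl group to the Re face of C2 and so give 2S. The step needs 1,4- over 1,2-addition and an intact ring C: the ring oxygen cannot reach the syn-periplanar geometry for β-oxygen elimination, and a low hydroxide loading at 30 °C with the C5 oxygen capped as its MOM ether should keep retro-oxa-Michael racemisation of 17 slow. The trisubstituted geranyl alkenes do not insert into aryl–rhodium bonds and the acetals are stable to aqueous base. The excess of 16 covers protodeboronation of this electron-rich boronic acid.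

Step 9
Reactants: 17 (2S)-6-geranyl-5,7-bis(methoxymethoxy)-2-[3-methoxy-4,5-bis(methoxymethoxy)phenyl]-2,3-dihydro-4H-chromen-4-one
Product: 18 (2S)-2-(3,4-dihydroxy-5-methoxyphenyl)-6-geranyl-5,7-dihydroxy-2,3-dihydro-4H-chromen-4-one (CNP0110161.1)
Conditions: HCl (3 M aq.)–MeOH (1:5), 45 °C, argon
Reagents that add atoms: none
Why: Acid-catalysed transacetalisation of the four methoxymethyl ethers to methanol (acetal cleavage) frees all phenols at once; flavanones hold their C2 configuration in acid, and the same cleavage is in routine use for geranylated polyhydroxyflavanones.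

**Compound list**

1 | phloroglucinol (benzene-1,3,5-triol) | Oc1cc(O)cc(O)c1 | starting material
2 | 5-(triisopropylsilyloxy)benzene-1,3-diol | CC(C)[Si](Oc1cc(O)cc(O)c1)(C(C)C)C(C)C | intermediate
3 | [3,5-bis(methoxymethoxy)phenoxy]triisopropylsilane | COCOc1cc(OCOC)cc(O[Si](C(C)C)(C(C)C)C(C)C)c1 | intermediate
4 | geranyl bromide, (2E)-1-bromo-3,7-dimethylocta-2,6-diene | CC(C)=CCC/C(C)=C/CBr | starting material
5 | [2,6-bis(methoxymethoxy)-4-(triisopropylsilyloxy)phenyl]lithium | [Li]c1c(OCOC)cc(O[Si](C(C)C)(C(C)C)C(C)C)cc1OCOC | intermediate (not isolated)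
6 | [4-geranyl-3,5-bis(methoxymethoxy)phenoxy]triisopropylsilane | CC(C)=CCC/C(C)=C/Cc1c(OCOC)cc(O[Si](C(C)C)(C(C)C)C(C)C)cc1OCOC | intermediate
7 | [2-bromo-4-geranyl-3,5-bis(methoxymethoxy)phenoxy]triisopropylsilane | CC(C)=CCC/C(C)=C/Cc1c(OCOC)cc(O[Si](C(C)C)(C(C)C)C(C)C)c(Br)c1OCOC | intermediate
8 | N-methoxy-N-methyl-3-(trimethylsilyl)prop-2-ynamide | CON(C)C(=O)C#C[Si](C)(C)C | starting material
9 | [3-geranyl-2,4-bis(methoxymethoxy)-6-(triisopropylsilyloxy)phenyl]lithium | [Li]c1c(O[Si](C(C)C)(C(C)C)C(C)C)cc(OCOC)c(C/C=C(\C)CCC=C(C)C)c1OCOC | intermediate (not isolated)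
10 | 1-[3-geranyl-2,4-bis(methoxymethoxy)-6-(triisopropylsilyloxy)phenyl]-3-(trimethylsilyl)prop-2-yn-1-one | C[Si](C)(C)C#CC(=O)c1c(O[Si](C(C)C)(C(C)C)C(C)C)cc(OCOC)c(C/C=C(\C)CCC=C(C)C)c1OCOC | intermediate (not isolated)
11 | 1-[3-geranyl-6-hydroxy-2,4-bis(methoxymethoxy)phenyl]prop-2-yn-1-one | C#CC(=O)c1c(O)cc(OCOC)c(C/C=C(\C)CCC=C(C)C)c1OCOC | intermediate (not isolated)
12 | 6-geranyl-5,7-bis(methoxymethoxy)-4H-chromen-4-one | O=c1ccoc2cc(OCOC)c(C/C=C(\C)CCC=C(C)C)c(OCOC)c12 | intermediate
13 | 3-methoxycatechol (3-methoxybenzene-1,2-diol) | COc1cccc(O)c1O | starting material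
14 | 1-methoxy-2,3-bis(methoxymethoxy)benzene | COCOc1cccc(OC)c1OCOC | intermediate
15 | 2-[3-methoxy-4,5-bis(methoxymethoxy)phenyl]-4,4,5,5-tetramethyl-1,3,2-dioxaborolane | COCOc1cc(B2OC(C)(C)C(C)(C)O2)cc(OC)c1OCOC | intermediate (not isolated)
16 | [3-methoxy-4,5-bis(methoxymethoxy)phenyl]boronic acid | COCOc1cc(B(O)O)cc(OC)c1OCOC | intermediate
17 | (2S)-6-geranyl-5,7-bis(methoxymethoxy)-2-[3-methoxy-4,5-bis(methoxymethoxy)phenyl]-2,3-dihydro-4H-chromen-4-one | COc1cc([C@@H]2CC(=O)c3c(cc(OCOC)c(C/C=C(\C)CCC=C(C)C)c3OCOC)O2)cc(OCOC)c1OCOC | intermediate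
18 | (2S)-2-(3,4-dihydroxy-5-methoxyphenyl)-6-[(2E)-3,7-dimethylocta-2,6-dien-1-yl]-5,7-dihydroxy-2,3-dihydro-4H-chromen-4-one | COc1cc([C@@H]2CC(=O)c3c(cc(O)c(C/C=C(\C)CCC=C(C)C)c3O)O2)cc(O)c1O | target

**Step count and risks**

Total step count: 9. Longest linear sequence: 7 (steps 1–5, 8, 9).

Steps most likely to fail:

Step 8. Insertion into the electron-rich chromone may be slow while the boronic acid protodeboronates, and enantiopurity may erode through weak facial discrimination or base-induced retro-oxa-Michael opening of the product. The fallback sets out from bromide 7 and comes back at 17; it would set C2 on an open chain and close ring C at C4–C4a.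
- Methyl 3,4-dihydroxy-5-methoxybenzoate would be protected (MeOCH2Cl, i-Pr2NEt) to methyl 3-methoxy-4,5-bis(methoxymethoxy)benzoate F1.
- Acylation of the lithium enolate of N-methoxy-N-methylacetamide by F1 would give N-methoxy-3-[3-methoxy-4,5-bis(methoxymethoxy)phenyl]-N-methyl-3-oxopropanamide F2.
- Transfer hydrogenation with RuCl(p-cymene)[(R,R)-TsDPEN] and HCO2H/Et3N would be expected to give (3R)-3-hydroxy-N-methoxy-3-[3-methoxy-4,5-bis(methoxymethoxy)phenyl]-N-methylpropanamide F3.
- Bromide 7 would be desilylated with Bu4NF to 2-bromo-4-geranyl-3,5-bis(methoxymethoxy)phenol F4.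
- Mitsunobu etherification of F4 with F3 (PPh3, diisopropyl azodicarboxylate), with inversion, would give (3S)-3-[2-bromo-4-geranyl-3,5-bis(methoxymethoxy)phenoxy]-N-methoxy-3-[3-methoxy-4,5-bis(methoxymethoxy)phenyl]-N-methylpropanamide F5.
- Bromine–lithium exchange (n-BuLi, THF, −78 °C) and Parham cyclisation of the aryllithium onto the Weinreb amide would then give 17.

Step 5. The hindered ortho-silyloxy aryllithium may undergo oxygen-to-carbon silyl migration before it is acylated, it may add in conjugate fashion to the ynamide, or the ring may close 5-exo instead of 6-endo. The fallback sets out from bromide 7 and comes back at 12; it would lithiate without a silyl group on oxygen and close ring C through an enaminone.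
- Bromide 7 would first be desilylated to the bromophenol F4 described above.
- The dianion of F4 (n-BuLi, 2.1 equiv, THF, −78 °C) would be acetylated with N-methoxy-N-methylacetamide to 1-[3-geranyl-6-hydroxy-2,4-bis(methoxymethoxy)phenyl]ethan-1-one F6.
- Condensation with Me2NCH(OMe)2 in toluene at 90 °C would give (2E)-3-(dimethylamino)-1-[3-geranyl-6-hydroxy-2,4-bis(methoxymethoxy)phenyl]prop-2-en-1-one F7.
- AcOH in CH2Cl2 would close F7 to chromone 12.

Step 9. While the last acetals are still being cleaved, the acid may cyclise the geranyl chain onto the flanking C5 and C7 phenols (chroman formation) or hydrate the alkenes. The fallback sets out from 17 and comes back at 18; it would replace solvolysis in protic acid by an aprotic transacetalisation.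
- Me3SiOTf and 2,2′-bipyridyl (CH2Cl2, 0 °C) would silylate each acetal oxygen and carry the methoxymethyl group off as a bipyridinium salt, to give (2S)-6-geranyl-2-[3-methoxy-4,5-bis(trimethylsilyloxy)phenyl]-5,7-bis(trimethylsilyloxy)-2,3-dihydro-4H-chromen-4-one F8.
- Water at neutral pH would then hydrolyse the aryl silyl ethers of F8 to 18 with no free strong acid present.

Further compounds
F1 | step 8 | methyl 3-methoxy-4,5-bis(methoxymethoxy)benzoate | COCOc1cc(C(=O)OC)cc(OC)c1OCOC
F2 | step 8 | N-methoxy-3-[3-methoxy-4,5-bis(methoxymethoxy)phenyl]-N-methyl-3-oxopropanamide | COCOc1cc(C(=O)CC(=O)N(C)OC)cc(OC)c1OCOC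
F3 | step 8 | (3R)-3-hydroxy-N-methoxy-3-[3-methoxy-4,5-bis(methoxymethoxy)phenyl]-N-methylpropanamide | CON(C)C(=O)C[C@@H](O)c1cc(OC)c(OCOC)c(OCOC)c1
F4 | step 8 | 2-bromo-4-geranyl-3,5-bis(methoxymethoxy)phenol | CC(C)=CCC/C(C)=C/Cc1c(OCOC)cc(O)c(Br)c1OCOC
F5 | step 8 | (3S)-3-[2-bromo-4-geranyl-3,5-bis(methoxymethoxy)phenoxy]-N-methoxy-3-[3-methoxy-4,5-bis(methoxymethoxy)phenyl]-N-methylpropanamide | CON(C)C(=O)C[C@H](Oc1cc(OCOC)c(C/C=C(\C)CCC=C(C)C)c(OCOC)c1Br)c1cc(OC)c(OCOC)c(OCOC)c1
F6 | step 5 | 1-[3-geranyl-6-hydroxy-2,4-bis(methoxymethoxy)phenyl]ethan-1-one | CC(=O)c1c(O)cc(OCOC)c(C/C=C(\C)CCC=C(C)C)c1OCOC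
F7 | step 5 | (2E)-3-(dimethylamino)-1-[3-geranyl-6-hydroxy-2,4-bis(methoxymethoxy)phenyl]prop-2-en-1-one | CN(C)/C=C/C(=O)c1c(O)cc(OCOC)c(C/C=C(\C)CCC=C(C)C)c1OCOC
F8 | step 9 | (2S)-6-geranyl-2-[3-methoxy-4,5-bis(trimethylsilyloxy)phenyl]-5,7-bis(trimethylsilyloxy)-2,3-dihydro-4H-chromen-4-one | COc1cc([C@@H]2CC(=O)c3c(cc(O[Si](C)(C)C)c(C/C=C(\C)CCC=C(C)C)c3O[Si](C)(C)C)O2)cc(O[Si](C)(C)C)c1O[Si](C)(C)C
A1 | direct plan | 3-methoxy-4,5-bis(methoxymethoxy)benzaldehyde | COCOc1cc(C=O)cc(OC)c1OCOC
A2 | direct plan | ethyl (2Z)-2,4-bis(trimethylsilyloxy)penta-2,4-dienoate | CCOC(=O)/C(O[Si](C)(C)C)=C/C(=C)O[Si](C)(C)C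
A3 | direct plan | ethyl (2S)-2-[3-methoxy-4,5-bis(methoxymethoxy)phenyl]-4-oxo-3,4-dihydro-2H-pyran-6-carboxylate | CCOC(=O)C1=CC(=O)C[C@@H](c2cc(OC)c(OCOC)c(OCOC)c2)O1
A4 | direct plan | (2S)-6-(2-diazoacetyl)-2-[3-methoxy-4,5-bis(methoxymethoxy)phenyl]-2,3-dihydro-4H-pyran-4-one | [N-]=[N+]=CC(=O)C1=CC(=O)C[C@@H](c2cc(OC)c(OCOC)c(OCOC)c2)O1
A5 | direct plan | (4E)-5,9-dimethyl-1-(triisopropylsilyloxy)deca-4,8-dien-1-yne | CC(C)=CCC/C(C)=C/CC#CO[Si](C(C)C)(C(C)C)C(C)C
A6 | direct plan | (2S)-6-geranyl-5-hydroxy-2-[3-methoxy-4,5-bis(methoxymethoxy)phenyl]-7-(triisopropylsilyloxy)-2,3-dihydro-4H-chromen-4-one | COc1cc([C@@H]2CC(=O)c3c(cc(O[Si](C(C)C)(C(C)C)C(C)C)c(C/C=C(\C)CCC=C(C)C)c3O)O2)cc(OCOC)c1OCOC
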